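## The problem

Compound 10, (4R)-8-benzoyl-5,7-dihydroxy-6-(3-methylbut-2-enyl)-4-phenylchroman-2-one, is a 3,4-dihydrocoumarin whose benzene ring (ring A) carries no hydrogen: going round from C4a it bears the lactone carbon C4, a hydroxyl at C5, a prenyl group at C6, a hydroxyl at C7, a benzoyl group at C8 and the lactone oxygen O1 at C8a. The only stereocentre is C4 (R), a diarylmethine; nothing else in the molecule can relay to it, so a reagent or catalyst must set it, and being β rather than α to the lactone carbonyl it should hold once formed. Two phenolic oxygens, O1 and O5, flank C4a and are equally placed to close a six-membered lactone onto C2, but only O1, next to the benzoyl group, may do so. A free O5 phenoxide could later take the acyl group over, so base must be kept from the finished lactone. The aryl ester opens with alkoxide, hydroxide or amines, the prenyl group between two phenols cyclises under acid or electrophilic halogen and is saturated by hydrogenation, and the phloroglucinol nucleus is oxidisable. The enabling feature is the make-up of the lactone ring: C2 is a single carbonyl carbon between C3 and O1, and C4 carries phenyl and hydrogen, so the ring is carbon monoxide inserted between the terminal carbon of a 1-phenylvinyl group and the neighbouring phenol oxygen, with hydrogen added at the inner carbon. Ring A with its three oxygens and the benzoyl group is available intact as 2,4,6-trihydroxybenzophenone (1), which reduces the task to placing three carbon substituents in a workable order and telling O5 from O1.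

## Retrosynthesis

**10 to 9 (O5–Si).** The O5–H of 10 is traced back to the O5 tert-butyldimethylsilyl ether 9. This is needed because a lactone-forming step on a substrate with O5 free would have two equivalent nucleophiles. A silyl ether is preferred to methyl, benzyl or acetal protection because its removal needs no Lewis acid (prenyl cyclisation), no hydrogen (prenyl saturation) and no base (lactone opening or O1-to-O5 acyl transfer). The forward step must free O5 under buffered, weakly acidic desilylation and touch nothing else.

**9 to 7 + 8 (C3–C2 and C2–O1).** Both bonds to the lactone carbonyl carbon are cut, which removes the ring, the stereocentre and one carbon at once and leaves the 2-(1-phenylvinyl)phenol 7 and carbon monoxide (8). The neighbouring cut at C4–C4a would call for acid-mediated arylation of a cinnamate-type acceptor, which is incompatible with the prenyl group and offers no handle on C4. Cutting C2–O1 alone leaves a 3,3-diarylpropanoic acid whose stereocentre still has to be made. The forward reaction needs a hydropalladation that is anti-Markovnikov and face-selective, a preference for the 1,1-disubstituted alkene over the trisubstituted prenyl alkene, acyl capture by O1 only (which the O5 silyl ether of 7 enforces) and near-neutral conditions.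

**7 to 6 (O–Si at the oxygen para to the benzoyl group).** Removing the silyl group gives triol 6. No earlier point is possible because the C-prenylation is run in aqueous base, which an aryl silyl ether para to a ketone does not survive. The forward step must pick the para hydroxyl out of three, on the strength of its higher acidity and the hydrogen bonding and shielding of the two ortho hydroxyls by the ketone.

**6 to 4 + 5 (ring carbon to prenyl CH2).** The prenyl group is cut from the last unsubstituted ring carbon, giving triol 4 and prenyl bromide (5). Prenylation must follow the iodination, since an ortho-prenylphenol would undergo iodoetherification. It must precede silyl ether and lactone, both of which are base-labile. With one open ring carbon left, the forward alkylation has no positional choice and only has to favour carbon over oxygen.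

**4 to 2 + 3 (aryl–vinyl bond).** The 1-phenylvinyl group is cut at its bond to ring A, giving aryl iodide 2 and (1-phenylvinyl)boronic acid (3). The alternative, methylenation of a second benzoyl group, could not distinguish two aryl ketones on one ring. The forward cross-coupling must tolerate three free phenols and a doubly ortho-substituted iodide.

**2 to 1 (C–I).** The iodine is removed to give 1, whose two open ring carbons are equivalent. The forward iodination therefore only has to stop at one halogen.

## Roads not taken

Alternative 1: ring A is built rather than bought, by cutting the arene bond C8–C8a.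
- Key step: Mg(OMe)2 in methanol opens the 2-pyrone methyl (3R)-3-[4-methoxy-2-oxo-6-(2-oxo-2-phenylethyl)-2H-pyran-3-yl]-3-phenylpropanoate A2 at its ring carbonyl. The phenacyl methylene then closes onto the new ester in a Claisen condensation to give methyl (3R)-3-(3-benzoyl-2,4-dihydroxy-6-methoxyphenyl)-3-phenylpropanoate A1.
- Merits: the polyketide logic places the benzoyl group and all three oxygens without aromatic substitution. O5 emerges as a methyl ether, so later lactonisation can only use O1. The stereocentre is installed on an open-chain precursor, away from a crowded arene, and in that respect this road is more secure than step 5 of the chosen plan.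
- Weak points: A2 is a multistep compound in its own right. Its stereocentre is β to an ester and sits on a carbon that is a stabilised leaving group, so methoxide can reverse the Michael addition and racemise it. After A1 the prenyl group must still be introduced at C6 under base beside an ester or lactone. The O5 methyl ether must finally be cleaved by a Lewis acid or hard nucleophile, conditions that cyclise the prenyl group and open the lactone.
- Comparison: against the better-founded stereocentre, the chosen plan takes ring A and the benzoyl group from 1 without effort, needs six steps, and removes its one protecting group with buffered fluoride.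

Alternative 2: the lactone oxygen is inserted last into a carbocycle, by cutting O1–C8a.
- Key step: m-CPBA with TfOH converts (3R)-4,6-dimethoxy-3-phenylindan-1-one A4 by Baeyer–Villiger aryl migration into (4R)-5,7-dimethoxy-4-phenylchroman-2-one A3.
- Merits: the stereocentre of A4 can come from established asymmetric conjugate-addition or hydrogenation chemistry, and the migration leaves it untouched. The position of the lactone oxygen is fixed by the carbon skeleton, not by a protecting group. On both counts this road is at least as good as the chosen one, where O1-versus-O5 discrimination depends on the silylation of step 4.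
- Weak points: both methoxy groups are meta to the migrating aryl carbon, so migration gets no conjugative help and CH2 migration or ring oxidation can compete. A3 still lacks the benzoyl and prenyl groups; Friedel–Crafts benzoylation must choose between C6 and C8 in the presence of a Lewis-acid-sensitive lactone. Two methyl ethers must then be cleaved beside prenyl and lactone. Gentler phenol protection would not survive peracid and strong acid.
- Comparison: the chosen plan installs every ring A substituent under mild conditions before the stereocentre exists and ends with a fluoride deprotection; it pays with a less certain asymmetric step.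

Alternative 3: ring A is assembled by a Danheiser benzannulation, cutting C8a–C8 and C6–C7.
- Key step: the 3-siloxycyclobutenone methyl (3S)-3-[3-(3-methylbut-2-enyl)-4-oxo-2-(triisopropylsilyloxy)cyclobut-2-en-1-yl]-3-phenylpropanoate A6, a mixture at the ring carbon, is heated with the racemic siloxyalkyne tert-butyldimethyl({1-phenyl-3-[(triisopropylsilyl)oxy]prop-2-yn-1-yl}oxy)silane A7. The product is methyl (3R)-3-{3-[(tert-butyldimethylsilyloxy)(phenyl)methyl]-2-hydroxy-5-(3-methylbut-2-enyl)-4,6-bis(triisopropylsilyloxy)phenyl}-3-phenylpropanoate A5, a mixture at the carbinol carbon. The descriptor changes from S in A6 to R in A5 only because the ring carbon gains priority on aromatisation.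
- Merits: all six ring A substituents are placed regiospecifically. Each oxygen has a different origin, so only O1 is free and no selective protection is needed, which is cleaner than step 4 of the chosen plan. The stereocentre comes from desymmetrisation of 3-phenylglutaric anhydride A8, independent of the arene.
- Weak points: A6 has to be built from A8 over several steps, and A7 is a multistep compound as well. The electrocyclic closure must form a hexasubstituted benzene carrying three bulky silyloxy-bearing groups. After A5 the carbinol must be unmasked selectively and oxidised on an electron-rich ring where an ortho-hydroxybenzylic position readily ionises to an ortho-quinone methide. Lactonisation and double desilylation follow. The step count is at least twice that of the chosen plan.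
- Comparison: the chosen plan answers with brevity and a purchased ring A; it pays with one selective silylation.

Key step: step 5

Assumption 1: 2,4,6-trihydroxybenzophenone (1) is treated as a purchased compound; it is otherwise one Friedel–Crafts or Hoesch acylation away from phloroglucinol.

Assumption 2: the sense of induction of a chiral bisphosphine on a 1-aryl alkene cannot be inferred from the 1-alkyl cases, so "(R,R)-DIOP" in step 5 stands for whichever ligand antipode delivers (4R), to be fixed by experiment.

## Route

Step 1
Reactants: 1 2,4,6-trihydroxybenzophenone
Product: 2 3-iodo-2,4,6-trihydroxybenzophenone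
Conditions: NIS (1.0 equiv, slow addition), MeCN, −20 → 0 °C, dark
Reagents that add atoms: N-iodosuccinimide, O=C1CCC(=O)N1I
Why: Electrophilic aromatic iodination of a phloroglucinol ring; the two open carbons of 1 are equivalent, so only mono against bis selectivity is needed, which one equivalent of NIS added slowly in the cold should secure because the first iodine lowers the reactivity of the remaining position. The halogen goes in now because an ortho-prenylphenol would undergo iodoetherification with the same reagent.

Step 2
Reactants: 2 3-iodo-2,4,6-trihydroxybenzophenone; 3 (1-phenylvinyl)boronic acid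
Product: 4 2,4,6-trihydroxy-3-(1-phenylvinyl)benzophenone
Conditions: Pd(OAc)2 (5 mol %), SPhos (10 mol %), K3PO4 (4 equiv), dioxane/H2O (degassed), 80 °C
Reagents that add atoms: none
Why: Suzuki–Miyaura cross-coupling; unprotected ortho-iodophenols are competent partners, and the dialkylbiarylphosphine ligand suits a doubly ortho-substituted, electron-rich aryl iodide and an α-substituted alkenylboronic acid. The product cannot cyclise, since addition of a flanking hydroxyl to the alkene would need a four-membered ring or anti-Markovnikov attack.

Step 3
Reactants: 4 2,4,6-trihydroxy-3-(1-phenylvinyl)benzophenone; 5 prenyl bromide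
Product: 6 2,4,6-trihydroxy-3-(3-methylbut-2-enyl)-5-(1-phenylvinyl)benzophenone
Conditions: 5 (1.05 equiv), aq. KOH (10 %), argon, 0 °C; then NaH2PO4 to pH 5
Reagents that add atoms: none
Why: C-Alkylation of a phloroglucinol polyanion, the standard entry to prenylated acylphloroglucinols; in water the phenoxide oxygens are solvated and the allylic bromide is taken up at carbon, here the single unsubstituted ring position. A small excess of 5 at 0 °C limits O-alkylation and a second, dearomatising alkylation, and base is harmless at this stage because neither silyl ether nor lactone is yet present.

Step 4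
Reactants: 6 2,4,6-trihydroxy-3-(3-methylbut-2-enyl)-5-(1-phenylvinyl)benzophenone
Product: 7 4-(tert-butyldimethylsilyloxy)-2,6-dihydroxy-3-(3-methylbut-2-enyl)-5-(1-phenylvinyl)benzophenone
Conditions: TBSCl (1.05 equiv), imidazole (2.2 equiv), DMF, 0 °C
Reagents that add atoms: tert-butyldimethylsilyl chloride, CC(C)(C)[Si](C)(C)Cl
Why: Silyl ether formation; the hydroxyl para to the benzoyl group is the most acidic of the three and the only one neither hydrogen-bonded to nor shielded by the ketone, the basis of para-selective protection of 2,4,6-trihydroxyaryl ketones. One equivalent of the chloride at 0 °C should stop at the mono-ether, and two ortho substituents do not prevent tert-butyldimethylsilylation of a phenol.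

Step 5
Reactants: 7 4-(tert-butyldimethylsilyloxy)-2,6-dihydroxy-3-(3-methylbut-2-enyl)-5-(1-phenylvinyl)benzophenone; 8 carbon monoxide
Product: 9 (4R)-8-benzoyl-5-(tert-butyldimethylsilyloxy)-7-hydroxy-6-(3-methylbut-2-enyl)-4-phenylchroman-2-one
Conditions: Pd(OAc)2 (5 mol %), (R,R)-DIOP (10 mol %), CO/H2 (1:1, 35 bar), CH2Cl2, 100 °C (autoclave)
Reagents that add atoms: none
Why: Under CO/H2 the divalent palladium acetate is converted into a bisphosphine palladium hydride, which adds across the 1,1-diarylethene of 7 with palladium on the terminal carbon (future C3) and hydrogen on the diaryl carbon (future C4); CO insertion gives the acylpalladium, and the C8a phenol captures it and regenerates the hydride, so H2 is a promoter and is not consumed. The closest known reaction type is the palladium/chiral bisphosphine cyclocarbonylation of 2-(1-substituted vinyl)phenols and anilines to 4-substituted six-membered lactones and lactams. The one ring closes by acyl substitution at the acyl carbon, a 6-exo-trig closure (equivalently C–O reductive elimination from a seven-membered acyl(aryloxo)palladium chelate). The C4 stereocentre is set by the alkene face that receives hydride, which the C2-symmetric ligand controls. Regiochemistry of hydropalladation is anti-Markovnikov because the alternative is a quaternary diarylalkylpalladium that cannot lead to a six-membered lactone. Lactone regiochemistry is secured by the O5 silyl ether, the C7 hydroxyl being meta to the side chain. The trisubstituted prenyl alkene is a far poorer hydride acceptor than the 1,1-disubstituted one, and C4, not being α to the carbonyl, cannot epimerise by enolisation.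

Step 6
Reactants: 9 (4R)-8-benzoyl-5-(tert-butyldimethylsilyloxy)-7-hydroxy-6-(3-methylbut-2-enyl)-4-phenylchroman-2-one
Product: 10 (4R)-8-benzoyl-5,7-dihydroxy-6-(3-methylbut-2-enyl)-4-phenylchroman-2-one
Conditions: HF·pyridine, pyridine, THF, 0 °C → rt
Reagents that add atoms: none
Why: Fluoride cleavage of an aryl silyl ether under buffered, weakly acidic conditions; the aryl lactone, which basic fluoride or alkoxide would open or pass to the liberated O5 phenoxide, should be untouched. The medium is not acidic enough to cyclise the prenyl group onto a neighbouring phenol, and C4 is not involved.

## Compound list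

1 | (2,4,6-trihydroxyphenyl)(phenyl)methanone (2,4,6-trihydroxybenzophenone) | O=C(c1ccccc1)c1c(O)cc(O)cc1O | starting material
2 | (2,4,6-trihydroxy-3-iodophenyl)(phenyl)methanone | O=C(c1ccccc1)c1c(O)cc(O)c(I)c1O | intermediate
3 | (1-phenylvinyl)boronic acid | OB(O)C(=C)c1ccccc1 | starting material
4 | [2,4,6-trihydroxy-3-(1-phenylvinyl)phenyl](phenyl)methanone | O=C(c1ccccc1)c1c(O)cc(O)c(C(=C)c2ccccc2)c1O | intermediate
5 | prenyl bromide (1-bromo-3-methylbut-2-ene) | CC(C)=CCBr | starting material
6 | [2,4,6-trihydroxy-3-(3-methylbut-2-enyl)-5-(1-phenylvinyl)phenyl](phenyl)methanone | CC(C)=CCc1c(O)c(C(=O)c2ccccc2)c(O)c(C(=C)c2ccccc2)c1O | intermediate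
7 | {4-(tert-butyldimethylsilyloxy)-2,6-dihydroxy-3-(3-methylbut-2-enyl)-5-(1-phenylvinyl)phenyl}(phenyl)methanone | CC(C)=CCc1c(O)c(C(=O)c2ccccc2)c(O)c(C(=C)c2ccccc2)c1O[Si](C)(C)C(C)(C)C | intermediate
8 | carbon monoxide | [C-]#[O+] | starting material
9 | (4R)-8-benzoyl-5-(tert-butyldimethylsilyloxy)-7-hydroxy-6-(3-methylbut-2-enyl)-4-phenylchroman-2-one | CC(C)=CCc1c(O)c(C(=O)c2ccccc2)c2c(c1O[Si](C)(C)C(C)(C)C)[C@@H](c1ccccc1)CC(=O)O2 | intermediate
10 | (4R)-8-benzoyl-5,7-dihydroxy-6-(3-methylbut-2-enyl)-4-phenylchroman-2-one | CC(C)=CCc1c(O)c(C(=O)c2ccccc2)c2c(c1O)[C@@H](c1ccccc1)CC(=O)O2 | target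

## Step count and risks

Total step count: 6. Longest linear sequence: 6 steps (1 → 2 → 4 → 6 → 7 → 9 → 10).

**Step 5 (key step).**
- Most likely failure: insufficient enantiofacial discrimination in the hydropalladation. The known substrates set a small alkyl group against an aryl group at the alkene carbon; here the ligand must tell a phenyl ring from a twisted, fully substituted aryl ring. Hydropalladation is also reversible at 100 °C, so selectivity can erode through β-hydride elimination and re-addition.
- Also possible: hydrogenation of the styrenic double bond by the hydride under H2, and slow turnover at an alkene flanked by a silyl ether and a chelated hydroxyl. Ligand, gas composition and pressure would be screened first.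
- Fallback: form the C4–phenyl bond enantioselectively on a planar coumarin instead of the C4–H bond. It sets out again from 1. Pechmann-type condensation with ethyl propiolate (ZnCl2, 90 °C) should give 8-benzoyl-5,7-dihydroxy-2H-chromen-2-one F1, to be separated from its 6-benzoyl isomer. C-prenylation at the only open ring A carbon under the conditions of step 3 should give 8-benzoyl-5,7-dihydroxy-6-(3-methylbut-2-enyl)-2H-chromen-2-one F2; the coumarin lactone, opened reversibly by the aqueous base, should reclose on acidification. Rhodium-catalysed asymmetric 1,4-addition of phenylboronic acid (Rh(acac)(C2H4)2, SEGPHOS of the appropriate handedness, dioxane/H2O, 60 °C) would then add phenyl at C4. The route is rejoined at 10.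

**Step 4.**
- Most likely failure: loss of site selectivity. The para hydroxyl is flanked on both sides, so silylation of the less hindered ortho hydroxyl next to the prenyl group, or over-silylation to a bis-ether, can compete.
- Fallback: make the bis-ether the intermediate. From 6, excess TBSOTf and 2,6-lutidine should give {2,4-bis(tert-butyldimethylsilyloxy)-6-hydroxy-3-(3-methylbut-2-enyl)-5-(1-phenylvinyl)phenyl}(phenyl)methanone F3. The last, chelated hydroxyl beside the bulkier 1-phenylvinyl group is expected to stay free; any regioisomeric bis-ether would be desilylated back to 6. Cyclocarbonylation as in step 5 would give (4R)-8-benzoyl-5,7-bis(tert-butyldimethylsilyloxy)-6-(3-methylbut-2-enyl)-4-phenylchroman-2-one F4. HF·pyridine would remove both silyl groups, rejoining the route at 10. This variant also masks O7 from the prenyl alkene during carbonylation.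

**Step 3.**
- Most likely failure: O-alkylation and double alkylation with dearomatisation competing with mono-C-prenylation, as is common for direct prenylation of phloroglucinols.
- Fallback: deliver the prenyl group through oxygen. From 4, palladium-catalysed O-alkylation of the most acidic, para hydroxyl (Pd(PPh3)4, tert-butyl 2-methylbut-3-en-2-yl carbonate, THF) should give {2,6-dihydroxy-4-[(2-methylbut-3-en-2-yl)oxy]-3-(1-phenylvinyl)phenyl}(phenyl)methanone F5. Aromatic Claisen rearrangement on heating in toluene can move the allyl unit only to the one free ortho carbon, with allylic inversion to the prenyl group. The route is rejoined at 6.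

**Step 2.**
- Most likely failure: protodeiodination of the very electron-rich iodophenoxide and protodeboronation of the α-substituted alkenylboronic acid outrunning a slow coupling at a doubly ortho-substituted centre.
- Fallback: mask the phenols so that the iodide is electron-poor and no phenoxide forms. From 2, Ac2O and pyridine should give 2-benzoyl-4-iodobenzene-1,3,5-triyl triacetate F6. Anhydrous Suzuki–Miyaura coupling with 3 (Pd(OAc)2, SPhos, K3PO4, toluene) should give 2-benzoyl-4-(1-phenylvinyl)benzene-1,3,5-triyl triacetate F7. Methanolysis (K2CO3, MeOH, 0 °C) rejoins the route at 4.

## Further compounds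

F1 | step 5 | 8-benzoyl-5,7-dihydroxy-2H-chromen-2-one | O=C(c1ccccc1)c1c(O)cc(O)c2ccc(=O)oc12
F2 | step 5 | 8-benzoyl-5,7-dihydroxy-6-(3-methylbut-2-enyl)-2H-chromen-2-one | CC(C)=CCc1c(O)c(C(=O)c2ccccc2)c2oc(=O)ccc2c1O
F3 | step 4 | {2,4-bis(tert-butyldimethylsilyloxy)-6-hydroxy-3-(3-methylbut-2-enyl)-5-(1-phenylvinyl)phenyl}(phenyl)methanone | CC(C)=CCc1c(O[Si](C)(C)C(C)(C)C)c(C(=O)c2ccccc2)c(O)c(C(=C)c2ccccc2)c1O[Si](C)(C)C(C)(C)C
F4 | step 4 | (4R)-8-benzoyl-5,7-bis(tert-butyldimethylsilyloxy)-6-(3-methylbut-2-enyl)-4-phenylchroman-2-one | CC(C)=CCc1c(O[Si](C)(C)C(C)(C)C)c(C(=O)c2ccccc2)c2c(c1O[Si](C)(C)C(C)(C)C)[C@@H](c1ccccc1)CC(=O)O2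
F5 | step 3 | {2,6-dihydroxy-4-[(2-methylbut-3-en-2-yl)oxy]-3-(1-phenylvinyl)phenyl}(phenyl)methanone | C=CC(C)(C)Oc1cc(O)c(C(=O)c2ccccc2)c(O)c1C(=C)c1ccccc1
F6 | step 2 | 2-benzoyl-4-iodobenzene-1,3,5-triyl triacetate | CC(=O)Oc1cc(OC(C)=O)c(C(=O)c2ccccc2)c(OC(C)=O)c1I
F7 | step 2 | 2-benzoyl-4-(1-phenylvinyl)benzene-1,3,5-triyl triacetate | CC(=O)Oc1cc(OC(C)=O)c(C(=O)c2ccccc2)c(OC(C)=O)c1C(=C)c1ccccc1
A1 | alternative 1 | methyl (3R)-3-(3-benzoyl-2,4-dihydroxy-6-methoxyphenyl)-3-phenylpropanoate | c1c(O)c(C(=O)c2ccccc2)c(O)c(c1OC)[C@@H](c1ccccc1)CC(=O)OC
A2 | alternative 1 | methyl (3R)-3-[4-methoxy-2-oxo-6-(2-oxo-2-phenylethyl)-2H-pyran-3-yl]-3-phenylpropanoate | O=c1oc(CC(=O)c2ccccc2)cc(OC)c1[C@@H](c1ccccc1)CC(=O)OC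
A3 | alternative 2 | (4R)-5,7-dimethoxy-4-phenylchroman-2-one | COc1cc(OC)c2c(c1)OC(=O)C[C@@H]2c1ccccc1
A4 | alternative 2 | (3R)-4,6-dimethoxy-3-phenylindan-1-one | COc1cc(OC)c2c(c1)C(=O)C[C@@H]2c1ccccc1
A5 | alternative 3 | methyl (3R)-3-{3-[(tert-butyldimethylsilyloxy)(phenyl)methyl]-2-hydroxy-5-(3-methylbut-2-enyl)-4,6-bis(triisopropylsilyloxy)phenyl}-3-phenylpropanoate, mixture at the carbinol carbon | CC(C)=CCc1c(O[Si](C(C)C)(C(C)C)C(C)C)c(C(O[Si](C)(C)C(C)(C)C)c2ccccc2)c(O)c(c1O[Si](C(C)C)(C(C)C)C(C)C)[C@@H](c1ccccc1)CC(=O)OC
A6 | alternative 3 | methyl (3S)-3-[3-(3-methylbut-2-enyl)-4-oxo-2-(triisopropylsilyloxy)cyclobut-2-en-1-yl]-3-phenylpropanoate, mixture at the ring carbon | CC(C)=CCC1=C(O[Si](C(C)C)(C(C)C)C(C)C)C(C1=O)[C@@H](c1ccccc1)CC(=O)OC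
A7 | alternative 3 | tert-butyldimethyl({1-phenyl-3-[(triisopropylsilyl)oxy]prop-2-yn-1-yl}oxy)silane, racemic | CC(C)[Si](OC#CC(O[Si](C)(C)C(C)(C)C)c1ccccc1)(C(C)C)C(C)C
A8 | alternative 3 | 3-phenylglutaric anhydride (4-phenyloxane-2,6-dione) | O=C1CC(CC(=O)O1)c1ccccc1
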